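## The problem

Target 14 is a trans-1-aryl-1,2-dihydronaphthalene. Ring A (7-hydroxy-6-methoxy) is fused through C4a and C8a to ring B, which carries a 4-hydroxy-3-methoxyphenyl group at C1, an acetoxymethyl group at C2 and a formyl group on the C3=C4 double bond. Only C1 and C2 are stereogenic, (1S,2R), with aryl and acetoxymethyl trans. No other stereocentre exists to relay from, so the absolute sense must come from a reagent or catalyst, while the trans relationship can be dictated by the geometry of the alkene that delivers C2 and C3. C1 is doubly benzylic, C2 is allylic, and the ring is two hydrogens away from an arylnaphthalene, so oxidants, hot acid and hydrogenation catalysts must be kept from the finished ring B. The enal, the primary acetate (which must sit on the C2 arm and on no phenol) and two free phenols restrict the end game to mild, non-basic, non-reducing conditions. The enabling feature is that C1 and C4 hang on the neighbouring ring A carbons C8a and C4a, so ring B is the formal [4+2] adduct of an ortho-quinodimethane of ring A with a C2=C3 alkene. Since C3=C4 is the dehydration product of a C4 carbinol beta to the formyl group, C4 can enter as an aryl aldehyde carbon and C1 as a diarylmethane CH2, which is the substitution pattern of a photoenol.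

## Retrosynthesis

14 ⇒ 13. The two phenols are unmasked last, by cleaving two aryl benzyl ethers of 13 (O–CH2Ph bonds). Benzyl is preferred to silyl or acetal protection because it survives palladium coupling under aqueous base, titanium alkoxide, light and amine base. Hydrogenolysis is ruled out by the enal, so the forward step must be a low-temperature Lewis-acid debenzylation that spares the acetate, the aryl methyl ethers and the alkene.

13 ⇒ 11. The C3=C4 bond is traced to the beta-hydroxy aldehyde 11 (C4–O cut, C3–H removed). The cut trades a sensitive conjugated system for a saturated ring and explains why only C1 and C2 need lasting control: C3 and C4 are erased. The forward reaction is a sulfonylation/elimination that must not touch C1 or C2; neither is alpha to the carbonyl.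

11 ⇒ 6 + 9 (through 10). C1–C2 and C3–C4 are cut together, the retro-Diels–Alder of ring B. Cuts of a single bond (C1–C8a, C1–C2 or C4–C4a) need a second ring-closing operation and a separate source of the C1/C2 relationship. This cut turns a tetralin with four contiguous stereocentres into the achiral diarylmethane aldehyde 6 and the four-carbon enal 9, which already carries the acetate. The forward step must generate the (E,E)-dienol 10 photochemically and trap it regioselectively, endo and on one face under a chiral titanium alkoxide complex.

6 ⇒ 3 + 5. The diarylmethane is cut at CH2–C8a into the formyl-substituted aryl boronate 3 and the benzylic bromide 5. The neighbouring option, an aryl anion alkylated by 5, needs the aldehyde masked and unmasked and risks halogen–metal exchange and Wurtz-type coupling. The palladium-catalysed sp2–sp3 coupling carries the free aldehyde. It must outrun protodeboronation of 3.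

3 ⇒ 2 ⇒ 1 and 5 ⇒ 4. The C–B bond of 3 comes from the C–Br bond of 2, and 2 from 6-bromovanillin 1 by O-benzylation. Bromide 5 comes from the commercial benzylic alcohol 4 by C–O to C–Br exchange. Each is a single standard operation on a benzene already bearing every ring substituent.

9 ⇒ 7 + 8. The enal is cut at its C=C bond into the symmetrical allylic diacetate 7 and crotonaldehyde 8. Cross-metathesis gives the (E)-enal in one step and avoids the statistical monoacylation and oxidation of a diol.

## Roads not taken

Alternative 1: Auxiliary-controlled conjugate arylation with enolate allylation. The cut is at C1–C8a and C2–C3 in an open chain. The aryl Grignard reagent A1 (ring A with its aldehyde masked as a dioxolane) would add, with CuBr·SMe2, to the N-feruloyl (S)-4-phenyloxazolidinone A2, and the enolate would be allylated in the same pot to give A3.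
- Merits: aryl cuprate additions to cinnamoyl 4-phenyloxazolidinones are among the most predictable ways to set a diaryl-substituted carbon. Diastereomers can be separated and the configuration assigned with confidence. No photochemistry is involved.
- Weak points: A1 is ortho-substituted and hindered. Trapping the magnesium/copper enolate with an allyl halide is sluggish and its selectivity at C2 is less secure than the addition. The key step closes no ring. From A3 the route needs reductive removal of the auxiliary, acetylation, oxidative cleavage of the allyl group, acetal hydrolysis, an intramolecular aldol condensation to close C3–C4, and debenzylation.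
- Comparison: this road is better in stereochemical predictability, since 11 depends on catalyst control that is less tested on a diarylmethane. The chosen plan sets against this a key step that forms both ring bonds and ring B at once, with the acetate and formyl groups already placed, leaving two steps after it instead of about six, and no stoichiometric auxiliary to attach and remove.

Alternative 2: Dienamine closure onto an in situ para-quinone methide. The cut is at C1–C2 with C3=C4 already present. Acid would dehydrate the racemic para-hydroxybenzhydrol A4 to a quinone methide while diphenylprolinol trimethylsilyl ether forms the dienamine of its tethered enal. The dienamine alpha carbon (C2) attacks C1 and gives A5.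
- Merits: the planar quinone methide erases the carbinol centre, so the racemate converges. Both C1 and C2 are set organocatalytically under mild conditions. The pendant phenol of the target is the activating group and needs no protection.
- Weak points: A5 carries the formyl group on C2 and the oxygenated methylene on C3, the reverse of 14. Correcting this needs reduction and acetylation at C2, then desilylation and allylic oxidation at C3. The C2 centre of A5 is alpha to an aldehyde and allylic, so epimerisation and double-bond migration into conjugation threaten until it is reduced. Alpha versus gamma attack of the dienamine must be controlled. A4, with its trisubstituted enal, takes longer to make than 6.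
- Comparison: this road has the gentler asymmetric step and avoids a Lewis-acid deprotection of the pendant ring. The chosen plan answers with a cycloadduct already at the correct oxidation pattern and with C2 never alpha to a carbonyl.

Alternative 3: Gold carbene arylation from a terminal alkyne. The cut is at C4–C4a. Ph3PAuNTf2 (monovalent gold) and 8-methylquinoline N-oxide would oxidise the alkyne of A6 to an alpha-oxo gold carbene at C4, which ring A attacks to give the beta-tetralone A7.
- Merits: the ring closure is catalytic, mild and free of diazo compounds. The attacking carbon is para to the benzyloxy group.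
- Weak points: the step creates no stereocentre, so C1 and C2 must come from a separate asymmetric synthesis of A6. The pendant aryl group can also reach the carbene through a six-membered transition state at its position para to methoxy, and the aryl acetate is the only bias against this. In A7, C2 is alpha to the ketone and can epimerise. C3 is a ketone and needs a one-carbon homologation to the conjugated aldehyde, for example enol triflate formation toward C4 and reductive carbonylation. The silyl ether, aryl acetate and benzyl ether then require three further protecting-group operations.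
- Comparison: this road needs no photochemical equipment and its cyclisation is probably the most scalable single step of the four plans. The chosen plan offsets this by forming all stereocentres and the correct C3/C4 functionality in the ring-forming step itself.

Key step: step 6

Assumption: the route is written for the TADDOL enantiomer that exposes the dienolate face leading to (1S,2R,3S,4S)-11.

## Route

Step 1
Reactants: 1 6-bromovanillin (2-bromo-4-hydroxy-5-methoxybenzaldehyde)
Product: 2 4-(benzyloxy)-2-bromo-5-methoxybenzaldehyde
Conditions: BnBr, K2CO3, DMF, rt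
Reagents that add atoms: benzyl bromide, BrCc1ccccc1
Why: Williamson etherification of the phenoxide; the aldehyde and the aryl bromide are inert to carbonate and benzyl bromide.

Step 2
Reactants: 2 4-(benzyloxy)-2-bromo-5-methoxybenzaldehyde
Product: 3 4-(benzyloxy)-5-methoxy-2-(4,4,5,5-tetramethyl-1,3,2-dioxaborolan-2-yl)benzaldehyde
Conditions: B2pin2, Pd(dppf)Cl2, KOAc, 1,4-dioxane, 90 °C
Reagents that add atoms: bis(pinacolato)diboron, CC1(C)OB(OC1(C)C)B1OC(C)(C)C(C)(C)O1
Why: Miyaura borylation; oxidative addition of zerovalent palladium to the C–Br bond is assisted by the ortho formyl group, and the weak acetate base leaves the aldehyde and the benzyl ether alone.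

Step 3
Reactants: 4 [4-(benzyloxy)-3-methoxyphenyl]methanol
Product: 5 1-(benzyloxy)-4-(bromomethyl)-2-methoxybenzene
Conditions: PBr3, CH2Cl2, 0 °C
Reagents that add atoms: phosphorus tribromide, BrP(Br)Br
Why: Bromide displaces the activated phosphite ester of the para-alkoxybenzylic alcohol quickly at 0 °C; the bromide is used directly without storage.

Step 4
Reactants: 3 4-(benzyloxy)-5-methoxy-2-(4,4,5,5-tetramethyl-1,3,2-dioxaborolan-2-yl)benzaldehyde; 5 1-(benzyloxy)-4-(bromomethyl)-2-methoxybenzene
Product: 6 4-(benzyloxy)-2-[4-(benzyloxy)-3-methoxybenzyl]-5-methoxybenzaldehyde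
Conditions: Pd(dppf)Cl2, Cs2CO3, THF/H2O (10:1), 70 °C
Reagents that add atoms: none
Why: Suzuki–Miyaura sp2–sp3 coupling; the benzylic bromide adds readily to zerovalent palladium and the benzylpalladium species has no beta hydrogen, so the diarylmethane forms cleanly with the aldehyde unprotected.

Step 5
Reactants: 7 (Z)-but-2-ene-1,4-diyl diacetate; 8 (E)-but-2-enal (crotonaldehyde, excess)
Product: 9 (E)-4-oxobut-2-en-1-yl acetate
Conditions: second-generation Hoveyda–Grubbs catalyst RuCl2(H2IMes)(=CH-C6H4-2-OiPr), CH2Cl2, 40 °C
Reagents that add atoms: none
Why: Olefin cross-metathesis between an electron-rich allylic acetate and an electron-poor enal that homodimerises slowly; the conjugated product is formed as the (E) isomer and both halves of 7 are used.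

Step 6
Reactants: 6 4-(benzyloxy)-2-[4-(benzyloxy)-3-methoxybenzyl]-5-methoxybenzaldehyde; 9 (E)-4-oxobut-2-en-1-yl acetate
Product: 11 [(1S,2R,3S,4S)-7-(benzyloxy)-1-[4-(benzyloxy)-3-methoxyphenyl]-3-formyl-4-hydroxy-6-methoxy-1,2,3,4-tetrahydronaphthalen-2-yl]methyl acetate, via photoenol (E,E)-hydroxy-ortho-quinodimethane 10 (not isolated)
Conditions: Ti(OiPr)4 (stoichiometric), TADDOL (enantiomer matched to the required configuration of 11), toluene, hν (366 nm), 0 °C
Reagents that add atoms: none
Why: Excitation of the aryl aldehyde of 6 and 1,5-hydrogen transfer from the doubly benzylic CH2 give the hydroxy-ortho-quinodimethane; the (Z)-dienol reverts thermally, while the (E)-dienol 10, with its aryl group also turned outward, is held as a titanium dienolate on the TADDOLate. The closest known reaction type is the titanium-alkoxide-promoted photoenolisation/Diels–Alder reaction of 2-alkylbenzaldehydes with enone and enal dienophiles, including its TADDOL-controlled enantioselective form, together with the trapping of 2-benzylbenzaldehyde photoenols by electron-poor alkenes. Ring B is closed by an intermolecular suprafacial [4+2] cycloaddition that forms C1–C2 and C3–C4 in one event and restores the aromatic sextet of ring A. The dienolate terminus remote from oxygen (C1) is the nucleophilic end and bonds to the enal beta carbon, and the titanium bridge between dienolate oxygen and formyl oxygen enforces the same pairing, so the formyl group lands on C3 beside the C4 carbinol. C1 and C4 follow from the (E,E) geometry of 10 (aryl and O–Ti cis), C2 and C3 are trans because the (E) alkene of 9 adds suprafacially, and the endo position of the titanium-bound formyl group places it cis to the C4 oxygen and the acetoxymethyl group trans to the C1 aryl. The absolute sense at all four centres comes from the TADDOLate aryl groups shielding one face of the planar dienolate. The step needs endo and enantiofacial selectivity: the first is secured by the two-point binding and by the exo site being the one that keeps CH2OAc away from the C1 aryl, the second rests on the ligand. The acetate travels on the dienophile, so C2 needs no later adjustment.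

Step 7
Reactants: 11 [(1S,2R,3S,4S)-7-(benzyloxy)-1-[4-(benzyloxy)-3-methoxyphenyl]-3-formyl-4-hydroxy-6-methoxy-1,2,3,4-tetrahydronaphthalen-2-yl]methyl acetate
Product: 13 [(1S,2R)-7-(benzyloxy)-1-[4-(benzyloxy)-3-methoxyphenyl]-3-formyl-6-methoxy-1,2-dihydronaphthalen-2-yl]methyl acetate, via C4 mesylate 12 (not isolated)
Conditions: MsCl, Et3N, CH2Cl2, 0 °C to rt
Reagents that add atoms: methanesulfonyl chloride, CS(=O)(=O)Cl (its atoms stay in 12 only)
Why: Mesylation of the benzylic carbinol and base-induced beta-elimination of the acidic C3–H (E1cB type) give the conjugated enal; C3 and C4 are erased, while C1 and C2 are not alpha to the carbonyl and keep their configuration.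

Step 8
Reactants: 13 [(1S,2R)-7-(benzyloxy)-1-[4-(benzyloxy)-3-methoxyphenyl]-3-formyl-6-methoxy-1,2-dihydronaphthalen-2-yl]methyl acetate
Product: 14 [(1S,2R)-3-formyl-7-hydroxy-1-(4-hydroxy-3-methoxyphenyl)-6-methoxy-1,2-dihydronaphthalen-2-yl]methyl acetate
Conditions: BCl3, C6HMe5, CH2Cl2, −78 °C
Reagents that add atoms: none
Why: Lewis-acid debenzylation with a cation scavenger; BCl3 is chelated by each benzyloxy/methoxy pair and pentamethylbenzene captures the benzyl cation by Friedel–Crafts alkylation, so at −78 °C the aryl methyl ethers, the acetate, the enal and both stereocentres remain untouched.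

## Compound list

1 | 6-bromovanillin (2-bromo-4-hydroxy-5-methoxybenzaldehyde) | COc1cc(C=O)c(Br)cc1O | starting material
2 | 4-(benzyloxy)-2-bromo-5-methoxybenzaldehyde | COc1cc(C=O)c(Br)cc1OCc1ccccc1 | intermediate
3 | 4-(benzyloxy)-5-methoxy-2-(4,4,5,5-tetramethyl-1,3,2-dioxaborolan-2-yl)benzaldehyde | COc1cc(C=O)c(B2OC(C)(C)C(C)(C)O2)cc1OCc1ccccc1 | intermediate
4 | [4-(benzyloxy)-3-methoxyphenyl]methanol | COc1cc(CO)ccc1OCc1ccccc1 | starting material
5 | 1-(benzyloxy)-4-(bromomethyl)-2-methoxybenzene | COc1cc(CBr)ccc1OCc1ccccc1 | intermediate
6 | 4-(benzyloxy)-2-[4-(benzyloxy)-3-methoxybenzyl]-5-methoxybenzaldehyde | COc1cc(Cc2cc(OCc3ccccc3)c(OC)cc2C=O)ccc1OCc1ccccc1 | intermediate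
7 | (Z)-but-2-ene-1,4-diyl diacetate | CC(=O)OC/C=C\COC(C)=O | starting material
8 | (E)-but-2-enal (crotonaldehyde) | C/C=C/C=O | starting material
9 | (E)-4-oxobut-2-en-1-yl acetate | CC(=O)OC/C=C/C=O | intermediate
10 | (E)-[(6E)-4-(benzyloxy)-6-[4-(benzyloxy)-3-methoxybenzylidene]-3-methoxycyclohexa-2,4-dien-1-ylidene]methanol, the photoenol, titanium-bound in the flask | O/C=C1\C=C(OC)C(OCc2ccccc2)=C/C1=C\c1ccc(OCc2ccccc2)c(OC)c1 | intermediate (not isolated)
11 | [(1S,2R,3S,4S)-7-(benzyloxy)-1-[4-(benzyloxy)-3-methoxyphenyl]-3-formyl-4-hydroxy-6-methoxy-1,2,3,4-tetrahydronaphthalen-2-yl]methyl acetate | COc1cc([C@H]2c3cc(OCc4ccccc4)c(OC)cc3[C@@H](O)[C@@H](C=O)[C@@H]2COC(C)=O)ccc1OCc1ccccc1 | intermediate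
12 | [(1S,2R,3S,4S)-7-(benzyloxy)-1-[4-(benzyloxy)-3-methoxyphenyl]-3-formyl-6-methoxy-4-[(methylsulfonyl)oxy]-1,2,3,4-tetrahydronaphthalen-2-yl]methyl acetate | COc1cc([C@H]2c3cc(OCc4ccccc4)c(OC)cc3[C@@H](OS(C)(=O)=O)[C@@H](C=O)[C@@H]2COC(C)=O)ccc1OCc1ccccc1 | intermediate (not isolated)
13 | [(1S,2R)-7-(benzyloxy)-1-[4-(benzyloxy)-3-methoxyphenyl]-3-formyl-6-methoxy-1,2-dihydronaphthalen-2-yl]methyl acetate | COc1cc([C@H]2c3cc(OCc4ccccc4)c(OC)cc3C=C(C=O)[C@@H]2COC(C)=O)ccc1OCc1ccccc1 | intermediate
14 | [(1S,2R)-3-formyl-7-hydroxy-1-(4-hydroxy-3-methoxyphenyl)-6-methoxy-1,2-dihydronaphthalen-2-yl]methyl acetate | COc1cc([C@H]2c3cc(O)c(OC)cc3C=C(C=O)[C@@H]2COC(C)=O)ccc1O | target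

## Step count and risk

Total steps: 8. Longest linear sequence: 6 steps (steps 1, 2, 4, 6, 7, 8).

Step 6 (key step). The most likely failure is insufficient enantiofacial discrimination: the trisubstituted, aryl-bearing diene terminus changes the shape of the dienolate in the titanium TADDOLate pocket compared with the 2-methyl cases. Other risks are erosion of endo selectivity (which would give the C1/C2 cis series), photochemical E/Z isomerisation of the enal, slow Meerwein–Ponndorf–Verley reduction or acetate exchange by titanium isopropoxide, and retro-aldol opening of the adduct on work-up. The fallback gives up catalyst control for resolution. Starting from 6 and 9, irradiation with Ti(OiPr)4 alone should give the racemic endo adduct F1. Treatment as in step 7 passes through the racemic mesylate F2 to the racemic enal F3. Preparative chromatography on a chiral stationary phase then separates 13 from its (1R,2S) enantiomer F4, and the route is rejoined at 13.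

Step 8. The risk is collateral Lewis-acid damage: cleavage of the primary acetate or of a guaiacyl methyl ether, or acid-driven aromatisation of the dihydronaphthalene while the enal holds extra BCl3. The fallback reverses the order of the last two operations. Starting from 11, hydrogenolysis (H2, Pd/C, EtOAc), while no alkene is present, should give the bisphenol hydroxy aldehyde F5. Its C4 carbinol is para to a free phenol, so it loses water under catalytic pyridinium p-toluenesulfonate through a quinone methide and arrives directly at 14. The point to watch there is hydrogenolysis of the C4 benzylic hydroxyl.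

Step 4. The risk is protodeboronation of the electron-rich, ortho-formyl boronate 3 and hydrolysis or homocoupling of the benzylic bromide under aqueous base before transmetalation. The fallback reverses the polarity of the coupling. Starting from 5, palladium-catalysed borylation (B2pin2, Pd(PPh3)4, KOAc) gives the benzylic boronate F6. F6 is coupled with bromo aldehyde 2 (Pd(dppf)Cl2, Cs2CO3, aqueous THF), whose oxidative addition is activated by the formyl group, to return at 6.

Step 5. The risk is incomplete cross-selectivity (homodimers, some Z isomer) and loss of the small, polymerisable enal on isolation. The fallback replaces metathesis by functional-group interconversion. Starting from 7, lipase-mediated monohydrolysis gives the (Z)-hydroxy acetate F7. Oxidation with [C5H5NH][CrO3Cl] (pyridinium chlorochromate) in CH2Cl2 gives the aldehyde with concurrent Z-to-E isomerisation and returns at 9.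

## Further compounds

F1 | step 6 | racemic endo cycloadduct, 1:1 mixture of 11 and its enantiomer | COc1cc([C@H]2c3cc(OCc4ccccc4)c(OC)cc3[C@@H](O)[C@@H](C=O)[C@@H]2COC(C)=O)ccc1OCc1ccccc1.COc1cc([C@@H]2c3cc(OCc4ccccc4)c(OC)cc3[C@H](O)[C@H](C=O)[C@H]2COC(C)=O)ccc1OCc1ccccc1
F2 | step 6 | racemic C4 mesylate, 1:1 mixture of 12 and its enantiomer (not isolated) | COc1cc([C@H]2c3cc(OCc4ccccc4)c(OC)cc3[C@@H](OS(C)(=O)=O)[C@@H](C=O)[C@@H]2COC(C)=O)ccc1OCc1ccccc1.COc1cc([C@@H]2c3cc(OCc4ccccc4)c(OC)cc3[C@H](OS(C)(=O)=O)[C@H](C=O)[C@H]2COC(C)=O)ccc1OCc1ccccc1
F3 | step 6 | racemic enal, 1:1 mixture of 13 and F4 | COc1cc([C@H]2c3cc(OCc4ccccc4)c(OC)cc3C=C(C=O)[C@@H]2COC(C)=O)ccc1OCc1ccccc1.COc1cc([C@@H]2c3cc(OCc4ccccc4)c(OC)cc3C=C(C=O)[C@H]2COC(C)=O)ccc1OCc1ccccc1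
F4 | step 6 | [(1R,2S)-7-(benzyloxy)-1-[4-(benzyloxy)-3-methoxyphenyl]-3-formyl-6-methoxy-1,2-dihydronaphthalen-2-yl]methyl acetate, enantiomer of 13 | COc1cc([C@@H]2c3cc(OCc4ccccc4)c(OC)cc3C=C(C=O)[C@H]2COC(C)=O)ccc1OCc1ccccc1
F5 | step 8 | [(1S,2R,3S,4S)-3-formyl-4,7-dihydroxy-1-(4-hydroxy-3-methoxyphenyl)-6-methoxy-1,2,3,4-tetrahydronaphthalen-2-yl]methyl acetate | COc1cc([C@H]2c3cc(O)c(OC)cc3[C@@H](O)[C@@H](C=O)[C@@H]2COC(C)=O)ccc1O
F6 | step 4 | 2-[4-(benzyloxy)-3-methoxybenzyl]-4,4,5,5-tetramethyl-1,3,2-dioxaborolane | COc1cc(CB2OC(C)(C)C(C)(C)O2)ccc1OCc1ccccc1
F7 | step 5 | (Z)-4-hydroxybut-2-en-1-yl acetate | CC(=O)OC/C=C\CO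
A1 | alternative 1 | [4-(benzyloxy)-2-(1,3-dioxolan-2-yl)-5-methoxyphenyl]magnesium bromide | COc1cc(C2OCCO2)c([Mg]Br)cc1OCc1ccccc1
A2 | alternative 1 | (4S)-3-[(2E)-3-[4-(benzyloxy)-3-methoxyphenyl]prop-2-enoyl]-4-phenyl-1,3-oxazolidin-2-one | COc1cc(/C=C/C(=O)N2[C@@H](c3ccccc3)COC2=O)ccc1OCc1ccccc1
A3 | alternative 1 | 2-allyl-3,3-diarylpropanoyl (S)-4-phenyloxazolidinone with C1 and C2 configured as in the target | COc1cc(ccc1OCc1ccccc1)[C@@H](c1cc(OCc2ccccc2)c(OC)cc1C1OCCO1)[C@H](CC=C)C(=O)N1[C@@H](c2ccccc2)COC1=O
A4 | alternative 2 | racemic 4-[4-(tert-butyldimethylsilyloxy)-2-[hydroxy(4-hydroxy-3-methoxyphenyl)methyl]-5-methoxyphenyl]-3-[(tert-butyldimethylsilyloxy)methyl]but-2-enal | COc1cc(C(O)c2cc(O[Si](C)(C)C(C)(C)C)c(OC)cc2C/C(CO[Si](C)(C)C(C)(C)C)=C/C=O)ccc1O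
A5 | alternative 2 | trans-1-aryl-3-(silyloxymethyl)-1,2-dihydronaphthalene-2-carbaldehyde | COc1cc([C@H]2c3cc(O[Si](C)(C)C(C)(C)C)c(OC)cc3C=C(CO[Si](C)(C)C(C)(C)C)[C@@H]2C=O)ccc1O
A6 | alternative 3 | 4-[1-[3-(benzyloxy)-4-methoxyphenyl]-2-[(tert-butyldimethylsilyloxy)methyl]but-3-yn-1-yl]-2-methoxyphenyl acetate, both centres configured as in the target | COc1cc([C@@H](c2ccc(OC)c(OCc3ccccc3)c2)[C@H](C#C)CO[Si](C)(C)C(C)(C)C)ccc1OC(C)=O
A7 | alternative 3 | trans-1-aryl-2-(silyloxymethyl) beta-tetralone (C3 ketone) | COc1cc([C@H]2c3cc(OCc4ccccc4)c(OC)cc3CC(=O)[C@@H]2CO[Si](C)(C)C(C)(C)C)ccc1OC(C)=O
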